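**Plan**

1. Labels C1–C11 follow the target SMILES: C1 and C11 are the angelate carbinols, C2 the free carbinol, C3 is CMe2, C4 the cyclobutane CH, C5 and C9 the bridgeheads, C6 is CHMe, C7 is CH2, C8 the ketone, C10 the quaternary CMe.
2. Retrosynthetic cuts, in order: the two angelate C–O bonds; C1–O and C11–O (osmylation of C11=C1); C6–CH3 (cuprate); C11=C1 (aldol condensation closing the seven-membered ring); C10–CH3 and C4–C3 (enolate methylation, prenyl Grignard); the cyclobutane bond C10–C5 (Wolff ring contraction); C5–C(=O) (gold cyclisation); C9–C10 and C8–Si (conjugate silylation–propargylation of cyclohexenone).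
3. Forward, the ring C4–C5–C6–C7–C8–C9 comes from cyclohexenone, a 5-exo-dig cyclisation adds a two-carbon bridge (bicyclo[3.2.1]octane), ring contraction gives the cyclobutane C4–C5–C10–C9, and the seven-membered ring C10–C11–C1–C2–C3–C4 is closed last.
4. Enabling feature: in the bicyclo[3.1.1]heptane made of C4, C5, C6–C8, C9 and C10, C10 is bonded to both bridgeheads and to one exocyclic carbon. It can therefore come from a bicyclo[3.2.1]octane in which C10 carries a diazo group next to a carbonyl on the non-enolisable bridgehead C5; the contraction leaves that carbonyl carbon on C10 as a carboxyl group, which becomes C11.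
5. Stereochemistry: C8 (and through it C9, C5 and the absolute configuration) from a catalytic enantioselective conjugate silylation; C10 and C4 from the two faces of the cyclobutane (silyl shielding, 1,3-diaxial blocking, bridgehead radical); C2 from a CBS reduction; C6 from cuprate addition anti to the C10 methyl; C1 and C11 from osmylation anti to the C2 ether.

Key step: step 6

Remark: "upper face" of the cyclobutane means the face that carries the C6–C8 bridge; "lower face" is the face on which C3 and C11 are attached in the target.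
Remark: in the tricyclo[5.4.0.0^{2,8}]undecane names, locants 1–11 correspond to C9, C10, C11, C1, C2, C3, C4, C5, C6, C7, C8.
Assumption: in the CBS reduction (step 13) the quaternary carbon C3 acts as the large and the vinylic carbon C1 as the small ketone substituent.

**Route**

Step 1
Reactants: 1 cyclohex-2-en-1-one; 2 2-[dimethyl(phenyl)silyl]-4,4,5,5-tetramethyl-1,3,2-dioxaborolane; 3 3-bromoprop-1-yne
Product: 5 (2S,3S)-3-[dimethyl(phenyl)silyl]-2-(prop-2-yn-1-yl)cyclohexan-1-one, via pinacolboron enolate 4 (not isolated)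
Conditions: CuCl (2 mol %), chiral imidazolinium salt (NHC precursor, 2.2 mol %), NaOt-Bu (4.4 mol %), THF, −78 °C; then MeLi (1.05 equiv), then 3, DMPU, −78 → −20 °C
Reagents that add atoms: none
Why: Tandem conjugate addition–enolate alkylation, in which the chiral NHC–copper silyl species should add to one face of the enone to set the silyl-bearing carbon C8 as (S) (the ligand enantiomer is chosen for this sense) and the lithium borate enolate made from 4 is alkylated at C9 anti to the bulky silyl group, giving the trans product.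

Step 2
Reactants: 5 (2S,3S)-3-[dimethyl(phenyl)silyl]-2-(prop-2-yn-1-yl)cyclohexan-1-one
Product: 6 tert-butyl{[(5S,6S)-5-[dimethyl(phenyl)silyl]-6-(prop-2-yn-1-yl)cyclohex-1-en-1-yl]oxy}dimethylsilane
Conditions: LDA (1.05 equiv), THF, −78 °C; TBSOTf, −78 → 0 °C
Reagents that add atoms: tert-butyldimethylsilyl trifluoromethanesulfonate, CC(C)(C)[Si](C)(C)OS(=O)(=O)C(F)(F)F
Why: Kinetic enolate formation and O-silylation, in which LDA should remove a proton from the unsubstituted α-methylene (the future C5) rather than from the hindered C9–H or the less acidic alkyne C–H, so the less substituted silyl enol ether forms and C8 and C9 stay untouched.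

Step 3
Reactants: 6 tert-butyl{[(5S,6S)-5-[dimethyl(phenyl)silyl]-6-(prop-2-yn-1-yl)cyclohex-1-en-1-yl]oxy}dimethylsilane
Product: 7 (1S,2S,5R)-2-[dimethyl(phenyl)silyl]-6-methylidenebicyclo[3.2.1]octan-8-one
Conditions: Ph3PAuCl (5 mol %), AgBF4 (5 mol %), CH2Cl2/MeOH (10:1), rt
Reagents that add atoms: none
Why: Gold(I)-catalysed 5-exo-dig carbocyclisation of a silyl enol ether onto the activated alkyne (Conia-ene type), in which C5 attacks the internal alkyne carbon and methanol takes the silyl group and protonates the vinylgold; the two-carbon bridge can only span C9 and C5 cis, so C5 is set by C9.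

Step 4
Reactants: 7 (1S,2S,5R)-2-[dimethyl(phenyl)silyl]-6-methylidenebicyclo[3.2.1]octan-8-one
Product: 8 (1S,2S,5R)-2-[dimethyl(phenyl)silyl]bicyclo[3.2.1]octane-6,8-dione
Conditions: O3, CH2Cl2/MeOH, −78 °C; then Me2S, −78 °C → rt
Reagents that add atoms: ozone, [O-][O+]=O
Why: Ozonolysis with reductive work-up cleaves the exocyclic 1,1-disubstituted alkene to the cyclopentanone carbonyl on C5, while the arylsilane and the non-enolisable C4 ketone should be inert at −78 °C.

Step 5
Reactants: 8 (1S,2S,5R)-2-[dimethyl(phenyl)silyl]bicyclo[3.2.1]octane-6,8-dione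
Product: 10 7-diazo-2-[dimethyl(phenyl)silyl]bicyclo[3.2.1]octane-6,8-dione, via trifluoroacetyl diketone 9 (not isolated)
Conditions: LiHMDS, THF, −78 °C; CF3CO2CH2CF3; aq. HCl work-up; then MsN3, Et3N, H2O (1 equiv), MeCN, rt
Reagents that add atoms: methanesulfonyl azide, CS(=O)(=O)N=[N+]=[N-]; 2,2,2-trifluoroethyl trifluoroacetate, FC(F)(F)COC(=O)C(F)(F)F (its CF3CO group stays only in 9)
Why: Regitz-type deacylative diazo transfer, in which both carbonyls flank the bridgehead C5 that cannot enolise, so the enolate, its trifluoroacetylation and the diazo group can arise only at the methylene C10.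

Step 6
Reactants: 10 7-diazo-2-[dimethyl(phenyl)silyl]bicyclo[3.2.1]octane-6,8-dione
Product: 12 methyl 2-[dimethyl(phenyl)silyl]-7-oxobicyclo[3.1.1]heptane-6-carboxylate, via ketene 11 (not isolated)
Conditions: hν (365 nm LED), degassed MeOH (0.02 M), rt
Reagents that add atoms: methanol, CO
Why: Excitation of the diazo ketone expels dinitrogen and the C5–C(=O) bond shifts to the carbene carbon C10 (Wolff rearrangement), giving ketene 11, which methanol traps as the methyl ester. The closest precedent is the photochemical Wolff ring contraction of bridged bicyclic α-diazo ketones (bicyclo[2.2.1] to bicyclo[2.1.1], bicyclo[3.2.1] to bicyclo[3.1.1]). The cyclobutane C4–C5–C10–C9 is closed not by cyclisation but by contraction of the five-membered ring through the 1,2-shift, the added strain being paid for by the loss of dinitrogen. C5 migrates with retention, and the new stereocentre C10 should be set when the ester enol is protonated on the open lower face next to sp2-hybridised C4, which places the ester syn to the C6–C8 bridge. Regiochemistry is fixed because C5 is the only group on the carbonyl carbon that can migrate, and chemoselectivity is secured by irradiating at 365 nm, where the diazo chromophore absorbs but neither the C4 ketone nor the cyclobutanone product should be excited.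

Step 7
Reactants: 12 methyl 2-[dimethyl(phenyl)silyl]-7-oxobicyclo[3.1.1]heptane-6-carboxylate; 13 (3-methylbut-2-en-1-yl)magnesium chloride
Product: 14 methyl 7-hydroxy-7-(2-methylbut-3-en-2-yl)-2-[dimethyl(phenyl)silyl]bicyclo[3.1.1]heptane-6-carboxylate
Conditions: 13 (1.3 equiv), THF, −78 °C; then H2O
Reagents that add atoms: none
Why: Allylic Grignard addition through the six-membered SE2′ transition state transfers the 1,1-dimethylallyl unit (C3 with C2=C1) to the strained cyclobutanone faster than to the ester, and because the upper face of C4 is covered by the SiMe2Ph group on C8 while the lower face carries only the C10 hydrogen, C3 should enter from below and the hydroxyl end on the upper face.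

Step 8
Reactants: 14 methyl 7-hydroxy-7-(2-methylbut-3-en-2-yl)-2-[dimethyl(phenyl)silyl]bicyclo[3.1.1]heptane-6-carboxylate
Product: 15 methyl 7-hydroxy-6-methyl-7-(2-methylbut-3-en-2-yl)-2-[dimethyl(phenyl)silyl]bicyclo[3.1.1]heptane-6-carboxylate
Conditions: LDA (2.3 equiv), THF/DMPU, −78 → −20 °C; MeI, −78 → 0 °C
Reagents that add atoms: iodomethane, CI
Why: Ester enolate alkylation (on the alkoxide–enolate dianion), in which the lower face of C10 is blocked by the 1,3-diaxial CMe2 group on C4, so iodomethane should attack from the upper face and leave the ester carbon, the future C11, on the lower face next to C3.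

Step 9
Reactants: 15 methyl 7-hydroxy-6-methyl-7-(2-methylbut-3-en-2-yl)-2-[dimethyl(phenyl)silyl]bicyclo[3.1.1]heptane-6-carboxylate
Product: 16 6-(hydroxymethyl)-6-methyl-7-(2-methylbut-3-en-2-yl)-2-[dimethyl(phenyl)silyl]bicyclo[3.1.1]heptan-7-ol
Conditions: LiAlH4, THF, 0 °C → rt
Reagents that add atoms: none
Why: Hydride reduction of the neopentyl ester with LiAlH4 gives the primary alcohol at C11 and leaves the alkene, the tertiary alcohol and the C–Si bond untouched.

Step 10
Reactants: 16 6-(hydroxymethyl)-6-methyl-7-(2-methylbut-3-en-2-yl)-2-[dimethyl(phenyl)silyl]bicyclo[3.1.1]heptan-7-ol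
Product: 17 7-hydroxy-6-methyl-7-(2-methylbut-3-en-2-yl)-2-[dimethyl(phenyl)silyl]bicyclo[3.1.1]heptane-6-carbaldehyde
Conditions: DMP, NaHCO3, CH2Cl2, 0 °C → rt
Reagents that add atoms: none
Why: Dess–Martin oxidation takes the primary alcohol to the aldehyde, which has no α-hydrogen and so cannot epimerise, and it cannot oxidise the tertiary alcohol.

Step 11
Reactants: 17 7-hydroxy-6-methyl-7-(2-methylbut-3-en-2-yl)-2-[dimethyl(phenyl)silyl]bicyclo[3.1.1]heptane-6-carbaldehyde
Product: 18 7-hydroxy-6-methyl-7-(2-methyl-3-oxobutan-2-yl)-2-[dimethyl(phenyl)silyl]bicyclo[3.1.1]heptane-6-carbaldehyde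
Conditions: PdCl2 (20 mol %), CuCl (1 equiv), O2 (1 atm), DMF/H2O (7:1), rt
Reagents that add atoms: water, O
Why: Wacker–Tsuji oxidation of the monosubstituted alkene with Markovnikov selectivity turns the vinyl group into the methyl ketone (C2 carbonyl, C1 methyl) under conditions that tolerate aldehydes and free hydroxyl groups.

Step 12
Reactants: 18 7-hydroxy-6-methyl-7-(2-methyl-3-oxobutan-2-yl)-2-[dimethyl(phenyl)silyl]bicyclo[3.1.1]heptane-6-carbaldehyde
Product: 19 7-hydroxy-11-[dimethyl(phenyl)silyl]-2,6,6-trimethyltricyclo[5.4.0.0^{2,8}]undec-3-en-5-one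
Conditions: Bn2NH·CF3CO2H (1 equiv), toluene, 70 °C
Reagents that add atoms: none
Why: Intramolecular aldol condensation under amine-salt catalysis, in which the C1 methyl is the only enolisable position and the aldehyde C11 the only electrophile within reach, the two chains are held 1,3-diaxial on the cyclobutane so that the seven-membered cis-enone can close, and the nearly neutral medium avoids the alkoxide that would start a retro-aldol loss of the C3 chain.

Step 13
Reactants: 19 7-hydroxy-11-[dimethyl(phenyl)silyl]-2,6,6-trimethyltricyclo[5.4.0.0^{2,8}]undec-3-en-5-one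
Product: 20 11-[dimethyl(phenyl)silyl]-2,6,6-trimethyltricyclo[5.4.0.0^{2,8}]undec-3-ene-5,7-diol
Conditions: (S)-Me-CBS (0.5 equiv), catecholborane, toluene, −78 °C
Reagents that add atoms: none
Why: Corey–Bakshi–Shibata reduction, a reagent-controlled 1,2-reduction in which the (S)-oxazaborolidine should deliver hydride to the face of C2 on the C9 side so that the new hydroxyl points to the C5 side as in the target, while catecholborane at −78 °C should leave the hindered tertiary alcohol alone.

Step 14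
Reactants: 20 11-[dimethyl(phenyl)silyl]-2,6,6-trimethyltricyclo[5.4.0.0^{2,8}]undec-3-ene-5,7-diol
Product: 21 11-[dimethyl(phenyl)silyl]-5-[(4-methoxybenzyl)oxy]-2,6,6-trimethyltricyclo[5.4.0.0^{2,8}]undec-3-en-7-ol
Conditions: NaH, PMBCl, Bu4NI, DMF, 0 °C → rt
Reagents that add atoms: 4-methoxybenzyl chloride, COc1ccc(CCl)cc1
Why: Williamson etherification, in which the secondary allylic alkoxide is benzylated while the tertiary C4 alkoxide, flanked by a quaternary carbon and two bridgeheads, should be too hindered to react.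

Step 15
Reactants: 21 11-[dimethyl(phenyl)silyl]-5-[(4-methoxybenzyl)oxy]-2,6,6-trimethyltricyclo[5.4.0.0^{2,8}]undec-3-en-7-ol
Product: 22 11-[dimethyl(phenyl)silyl]-5-[(4-methoxybenzyl)oxy]-2,6,6-trimethyltricyclo[5.4.0.0^{2,8}]undec-3-en-7-yl methyl oxalate
Conditions: ClCOCO2Me, DMAP, pyridine, CH2Cl2, 0 °C → rt
Reagents that add atoms: methyl chlorooxoacetate, COC(=O)C(=O)Cl
Why: DMAP-catalysed acylation of the tertiary alcohol with the small and very reactive methyl oxalyl chloride gives the mixed oxalate needed for radical deoxygenation, and elimination is impossible because C4 is now a bridgehead.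

Step 16
Reactants: 22 11-[dimethyl(phenyl)silyl]-5-[(4-methoxybenzyl)oxy]-2,6,6-trimethyltricyclo[5.4.0.0^{2,8}]undec-3-en-7-yl methyl oxalate
Product: 23 {5-[(4-methoxybenzyl)oxy]-2,6,6-trimethyltricyclo[5.4.0.0^{2,8}]undec-3-en-11-yl}dimethyl(phenyl)silane
Conditions: Bu3SnH, AIBN, toluene, 110 °C
Reagents that add atoms: none
Why: Barton–McCombie-type radical deoxygenation of a tertiary methyl oxalate, in which fragmentation gives the bridgehead radical at C4 whose only open face is the upper one because C3 is tied into the seven-membered ring below, so hydrogen transfer from the stannane necessarily gives the C4–H configuration of the target.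

Step 17
Reactants: 23 {5-[(4-methoxybenzyl)oxy]-2,6,6-trimethyltricyclo[5.4.0.0^{2,8}]undec-3-en-11-yl}dimethyl(phenyl)silane
Product: 24 5-[(4-methoxybenzyl)oxy]-2,6,6-trimethyltricyclo[5.4.0.0^{2,8}]undec-3-en-11-ol
Conditions: KH, t-BuOOH, NMP, 0 °C → rt; then TBAF, 70 °C
Reagents that add atoms: tert-butyl hydroperoxide, CC(C)(C)OO
Why: Fleming–Tamao oxidation in its basic peroxide–fluoride form replaces the C8–SiMe2Ph bond by C8–OH with retention and, having no electrophilic oxidant, should spare the alkene and the PMB ether.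

Step 18
Reactants: 24 5-[(4-methoxybenzyl)oxy]-2,6,6-trimethyltricyclo[5.4.0.0^{2,8}]undec-3-en-11-ol
Product: 25 5-[(4-methoxybenzyl)oxy]-2,6,6-trimethyltricyclo[5.4.0.0^{2,8}]undec-3-en-11-one
Conditions: DMP, NaHCO3, CH2Cl2, rt
Reagents that add atoms: none
Why: Dess–Martin oxidation of the secondary alcohol gives the C8 ketone and removes the auxiliary stereocentre that has done its work.

Step 19
Reactants: 25 5-[(4-methoxybenzyl)oxy]-2,6,6-trimethyltricyclo[5.4.0.0^{2,8}]undec-3-en-11-one
Product: 27 5-[(4-methoxybenzyl)oxy]-2,6,6-trimethyltricyclo[5.4.0.0^{2,8}]undeca-3,9-dien-11-one, via trimethylsilyl enol ether 26 (not isolated)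
Conditions: LiHMDS, TMSCl, THF, −78 °C; then Pd(OAc)2 (1.1 equiv), MeCN, rt
Reagents that add atoms: chlorotrimethylsilane, C[Si](C)(C)Cl (its Me3Si group stays only in 26)
Why: Saegusa–Ito dehydrogenation, in which the ketone can enolise only toward C7 because C9 is a bridgehead, so silyl enol ether 26 and then the C6=C7 enone should form with complete regiocontrol.

Step 20
Reactants: 27 5-[(4-methoxybenzyl)oxy]-2,6,6-trimethyltricyclo[5.4.0.0^{2,8}]undeca-3,9-dien-11-one
Product: 28 5-[(4-methoxybenzyl)oxy]-2,6,6,9-tetramethyltricyclo[5.4.0.0^{2,8}]undec-3-en-11-one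
Conditions: Me2CuLi (from MeLi and CuI), Et2O, −78 → −20 °C; then H2O
Reagents that add atoms: lithium dimethylcuprate, [Li+].C[Cu-]C
Why: Cuprate conjugate addition to the bicyclo[3.1.1]heptenone, in which the methyl group on C10 covers one face of the enone and only the hydrogen on C4 the other, so the new methyl should add to C6 from the C4 side as the target requires.

Step 21
Reactants: 28 5-[(4-methoxybenzyl)oxy]-2,6,6,9-tetramethyltricyclo[5.4.0.0^{2,8}]undec-3-en-11-one
Product: 29 3,4-dihydroxy-5-[(4-methoxybenzyl)oxy]-2,6,6,9-tetramethyltricyclo[5.4.0.0^{2,8}]undecan-11-one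
Conditions: OsO4 (10 mol %), NMO, acetone/H2O (4:1), rt
Reagents that add atoms: osmium tetroxide, O=[Os](=O)(=O)=O; 4-methylmorpholine N-oxide, C[N+]1([O-])CCOCC1; water, O
Why: Upjohn dihydroxylation, in which osmium tetroxide adds syn to C11=C1 on the face opposite the allylic ether oxygen at C2 and should give the C1/C11 cis-diol trans to the C2 oxygen.

Step 22
Reactants: 29 3,4-dihydroxy-5-[(4-methoxybenzyl)oxy]-2,6,6,9-tetramethyltricyclo[5.4.0.0^{2,8}]undecan-11-one; 30 (2Z)-2-methylbut-2-enoic acid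
Product: 32 5-[(4-methoxybenzyl)oxy]-2,6,6,9-tetramethyl-11-oxotricyclo[5.4.0.0^{2,8}]undecane-3,4-diyl bis[(2Z)-2-methylbut-2-enoate], via mixed anhydride 31 (not isolated)
Conditions: 30 (6 equiv), 2,4,6-Cl3C6H2COCl, Et3N, toluene, rt; then 29, 80 °C
Reagents that add atoms: 2,4,6-trichlorobenzoyl chloride, O=C(Cl)c1c(Cl)cc(Cl)cc1Cl (its aroyl group stays only in 31)
Why: Yamaguchi-type esterification through the mixed 2,4,6-trichlorobenzoic anhydride without a nucleophilic catalyst, conditions chosen to acylate both hindered secondary alcohols while keeping the (Z) geometry of the angelate.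

Step 23
Reactants: 32 5-[(4-methoxybenzyl)oxy]-2,6,6,9-tetramethyl-11-oxotricyclo[5.4.0.0^{2,8}]undecane-3,4-diyl bis[(2Z)-2-methylbut-2-enoate]
Product: 33 5-hydroxy-2,6,6,9-tetramethyl-11-oxotricyclo[5.4.0.0^{2,8}]undecane-3,4-diyl bis[(2Z)-2-methylbut-2-enoate]
Conditions: DDQ, CH2Cl2/pH 7 buffer, 0 °C → rt
Reagents that add atoms: none
Why: Oxidative cleavage of the p-methoxybenzyl ether with DDQ in buffered wet dichloromethane should free the C2 hydroxyl without affecting the angelate esters or the ketone.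

**Compound list**

1 | cyclohex-2-en-1-one | O=C1C=CCCC1 | starting material
2 | 2-[dimethyl(phenyl)silyl]-4,4,5,5-tetramethyl-1,3,2-dioxaborolane (PhMe2Si–Bpin) | C[Si](C)(c1ccccc1)B1OC(C)(C)C(C)(C)O1 | starting material
3 | 3-bromoprop-1-yne (propargyl bromide) | C#CCBr | starting material
4 | pinacolboron enolate, 2-{[(3S)-3-[dimethyl(phenyl)silyl]cyclohex-1-en-1-yl]oxy}-4,4,5,5-tetramethyl-1,3,2-dioxaborolane | CC1(C)OB(OC2=C[C@@H]([Si](C)(C)c3ccccc3)CCC2)OC1(C)C | intermediate
5 | (2S,3S)-3-[dimethyl(phenyl)silyl]-2-(prop-2-yn-1-yl)cyclohexan-1-one (substituents trans) | O=C1[C@H](CC#C)[C@@H]([Si](C)(C)c2ccccc2)CCC1 | intermediate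
6 | tert-butyl{[(5S,6S)-5-[dimethyl(phenyl)silyl]-6-(prop-2-yn-1-yl)cyclohex-1-en-1-yl]oxy}dimethylsilane | CC(C)(C)[Si](C)(C)OC1=CCC[C@H]([Si](C)(C)c2ccccc2)[C@H]1CC#C | intermediate
7 | (1S,2S,5R)-2-[dimethyl(phenyl)silyl]-6-methylidenebicyclo[3.2.1]octan-8-one (silyl on the side of the C8 ketone bridge) | O=C1[C@@H]2CC[C@H]([Si](C)(C)c3ccccc3)[C@H]1CC2=C | intermediate
8 | (1S,2S,5R)-2-[dimethyl(phenyl)silyl]bicyclo[3.2.1]octane-6,8-dione | O=C1[C@@H]2CC[C@H]([Si](C)(C)c3ccccc3)[C@H]1CC2=O | intermediate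
9 | 7-(trifluoroacetyl) derivative of 8 (acyl group on C10, configuration there not defined) | O=C1[C@@H]2CC[C@H]([Si](C)(C)c3ccccc3)[C@H]1C(C(=O)C(F)(F)F)C2=O | intermediate
10 | 7-diazo-2-[dimethyl(phenyl)silyl]bicyclo[3.2.1]octane-6,8-dione (diazo on C10, ring stereocentres as in 8) | O=C1[C@@H]2CC[C@H]([Si](C)(C)c3ccccc3)[C@H]1C(=[N+]=[N-])C2=O | intermediate
11 | ketene, 2-[dimethyl(phenyl)silyl]-6-(oxomethylidene)bicyclo[3.1.1]heptan-7-one | O=C1[C@@H]2CC[C@H]([Si](C)(C)c3ccccc3)[C@H]1C2=C=O | intermediate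
12 | methyl 2-[dimethyl(phenyl)silyl]-7-oxobicyclo[3.1.1]heptane-6-carboxylate (ester syn to the C2–C4 bridge, silyl on the side of the C7 ketone) | O=C1[C@@H]2CC[C@H]([Si](C)(C)c3ccccc3)[C@H]1[C@H]2C(=O)OC | intermediate
13 | (3-methylbut-2-en-1-yl)magnesium chloride (prenylmagnesium chloride) | CC(C)=CC[Mg]Cl | starting material
14 | methyl 7-hydroxy-7-(2-methylbut-3-en-2-yl)-2-[dimethyl(phenyl)silyl]bicyclo[3.1.1]heptane-6-carboxylate (7-OH and 6-CO2Me syn to the C2–C4 bridge) | C=CC(C)(C)[C@@]1(O)[C@@H]2CC[C@H]([Si](C)(C)c3ccccc3)[C@H]1[C@H]2C(=O)OC | intermediate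
15 | methyl 7-hydroxy-6-methyl-7-(2-methylbut-3-en-2-yl)-2-[dimethyl(phenyl)silyl]bicyclo[3.1.1]heptane-6-carboxylate (6-CH3 and 7-OH syn to the C2–C4 bridge, ester and dimethylallyl group anti) | C=CC(C)(C)[C@@]1(O)[C@@H]2CC[C@H]([Si](C)(C)c3ccccc3)[C@H]1[C@]2(C)C(=O)OC | intermediate
16 | 6-(hydroxymethyl)-6-methyl-7-(2-methylbut-3-en-2-yl)-2-[dimethyl(phenyl)silyl]bicyclo[3.1.1]heptan-7-ol (configuration as in 15) | C=CC(C)(C)[C@@]1(O)[C@@H]2CC[C@H]([Si](C)(C)c3ccccc3)[C@H]1[C@]2(C)CO | intermediate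
17 | 7-hydroxy-6-methyl-7-(2-methylbut-3-en-2-yl)-2-[dimethyl(phenyl)silyl]bicyclo[3.1.1]heptane-6-carbaldehyde (configuration as in 15) | C=CC(C)(C)[C@@]1(O)[C@@H]2CC[C@H]([Si](C)(C)c3ccccc3)[C@H]1[C@]2(C)C=O | intermediate
18 | 7-hydroxy-6-methyl-7-(2-methyl-3-oxobutan-2-yl)-2-[dimethyl(phenyl)silyl]bicyclo[3.1.1]heptane-6-carbaldehyde (configuration as in 15) | CC(=O)C(C)(C)[C@@]1(O)[C@@H]2CC[C@H]([Si](C)(C)c3ccccc3)[C@H]1[C@]2(C)C=O | intermediate
19 | 7-hydroxy-11-[dimethyl(phenyl)silyl]-2,6,6-trimethyltricyclo[5.4.0.0^{2,8}]undec-3-en-5-one (C11=C1–C2=O enone, 4-OH on the upper face, 8-silyl) | O=C1C(C)(C)[C@@]2(O)[C@@H]3CC[C@H]([Si](C)(C)c4ccccc4)[C@H]2[C@]3(C)C=C1 | intermediate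
20 | 11-[dimethyl(phenyl)silyl]-2,6,6-trimethyltricyclo[5.4.0.0^{2,8}]undec-3-ene-5,7-diol (C2–OH on the C5 side) | O[C@H]1C(C)(C)[C@@]2(O)[C@@H]3CC[C@H]([Si](C)(C)c4ccccc4)[C@H]2[C@]3(C)C=C1 | intermediate
21 | 11-[dimethyl(phenyl)silyl]-5-[(4-methoxybenzyl)oxy]-2,6,6-trimethyltricyclo[5.4.0.0^{2,8}]undec-3-en-7-ol | COc1ccc(CO[C@H]2C(C)(C)[C@@]3(O)[C@@H]4CC[C@H]([Si](C)(C)c5ccccc5)[C@H]3[C@]4(C)C=C2)cc1 | intermediate
22 | 11-[dimethyl(phenyl)silyl]-5-[(4-methoxybenzyl)oxy]-2,6,6-trimethyltricyclo[5.4.0.0^{2,8}]undec-3-en-7-yl methyl oxalate | COc1ccc(CO[C@H]2C(C)(C)[C@@]3(OC(=O)C(=O)OC)[C@@H]4CC[C@H]([Si](C)(C)c5ccccc5)[C@H]3[C@]4(C)C=C2)cc1 | intermediate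
23 | {5-[(4-methoxybenzyl)oxy]-2,6,6-trimethyltricyclo[5.4.0.0^{2,8}]undec-3-en-11-yl}dimethyl(phenyl)silane (C4–H on the upper face) | COc1ccc(CO[C@H]2C(C)(C)[C@H]3[C@@H]4CC[C@H]([Si](C)(C)c5ccccc5)[C@H]3[C@]4(C)C=C2)cc1 | intermediate
24 | 5-[(4-methoxybenzyl)oxy]-2,6,6-trimethyltricyclo[5.4.0.0^{2,8}]undec-3-en-11-ol (C8–OH where the silyl group was) | COc1ccc(CO[C@H]2C(C)(C)[C@H]3[C@@H]4CC[C@H](O)[C@H]3[C@]4(C)C=C2)cc1 | intermediate
25 | 5-[(4-methoxybenzyl)oxy]-2,6,6-trimethyltricyclo[5.4.0.0^{2,8}]undec-3-en-11-one | COc1ccc(CO[C@H]2C(C)(C)[C@H]3[C@@H]4CCC(=O)[C@H]3[C@]4(C)C=C2)cc1 | intermediate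
26 | trimethylsilyl enol ether of 25, {[5-[(4-methoxybenzyl)oxy]-2,6,6-trimethyltricyclo[5.4.0.0^{2,8}]undeca-3,10-dien-11-yl]oxy}trimethylsilane | COc1ccc(CO[C@H]2C(C)(C)[C@H]3[C@@H]4CC=C(O[Si](C)(C)C)[C@H]3[C@]4(C)C=C2)cc1 | intermediate
27 | 5-[(4-methoxybenzyl)oxy]-2,6,6-trimethyltricyclo[5.4.0.0^{2,8}]undeca-3,9-dien-11-one | COc1ccc(CO[C@H]2C(C)(C)[C@H]3[C@@H]4C=CC(=O)[C@H]3[C@]4(C)C=C2)cc1 | intermediate
28 | 5-[(4-methoxybenzyl)oxy]-2,6,6,9-tetramethyltricyclo[5.4.0.0^{2,8}]undec-3-en-11-one (C6 methyl on the C4 side) | COc1ccc(CO[C@H]2C(C)(C)[C@H]3[C@@H]4[C@H](C)CC(=O)[C@H]3[C@]4(C)C=C2)cc1 | intermediate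
29 | 3,4-dihydroxy-5-[(4-methoxybenzyl)oxy]-2,6,6,9-tetramethyltricyclo[5.4.0.0^{2,8}]undecan-11-one (C1/C11 diol cis, trans to the C2 ether) | O[C@@H]1[C@@H](OCc2ccc(OC)cc2)C(C)(C)[C@H]3[C@@H]4[C@H](C)CC(=O)[C@H]3[C@]4(C)[C@@H]1O | intermediate
30 | (2Z)-2-methylbut-2-enoic acid (angelic acid) | C/C=C(/C)C(=O)O | starting material
31 | mixed anhydride, (2Z)-2-methylbut-2-enoic 2,4,6-trichlorobenzoic anhydride | C/C=C(/C)C(=O)OC(=O)c1c(Cl)cc(Cl)cc1Cl | intermediate
32 | 5-[(4-methoxybenzyl)oxy]-2,6,6,9-tetramethyl-11-oxotricyclo[5.4.0.0^{2,8}]undecane-3,4-diyl bis[(2Z)-2-methylbut-2-enoate] | C/C=C(/C)C(=O)O[C@@H]1[C@@H](OCc2ccc(OC)cc2)C(C)(C)[C@H]3[C@@H]4[C@H](C)CC(=O)[C@H]3[C@]4(C)[C@@H]1OC(=O)/C(C)=C\C | intermediate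
33 | 5-hydroxy-2,6,6,9-tetramethyl-11-oxotricyclo[5.4.0.0^{2,8}]undecane-3,4-diyl bis[(2Z)-2-methylbut-2-enoate] (CNP0344448.1) | C/C=C(/C)C(=O)O[C@@H]1[C@@H](O)C(C)(C)[C@H]2[C@@H]3[C@H](C)CC(=O)[C@H]2[C@]3(C)[C@@H]1OC(=O)/C(C)=C\C | target

**Step count and risks**

Total steps: 23. Longest linear sequence: 23 steps (from 1).

Step 6 (Wolff contraction). The contraction adds strain, so the carbene may insert into the O–H bond of methanol instead of rearranging. The unprotected non-enolisable 1,3-diketone may also open by retro-Claisen attack, or the cyclobutanone formed may be photolysed further. The fallback is a quasi-Favorskii contraction on a protected ketone and sets out from 7. Ketalisation with ethylene glycol (TMSOCH2CH2OTMS, cat. TMSOTf) would give the dioxolane F1, and ozonolysis the ketal ketone F2. Enolate bromination (LiHMDS; NBS) would give the α-bromo ketone F3. Sodium methoxide in methanol would then add to the carbonyl and shift C5 to C10 with loss of bromide (semibenzilic mechanism), giving the ketal ester F4; C10 should settle under these conditions to the epimer with the ester away from the axial dioxolane oxygen. Aqueous acid would remove the dioxolane, and the route is rejoined at 12.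

Step 8 (C10 methylation). Enolisation of the shielded C10–H may be slow, and the alkylation has to push the ester into a 1,3-diaxial position next to the CMe2 group, so conversion may stall. The fallback makes the quaternary centre at the aldehyde oxidation level and sets out from 14. LiAlH4 reduction would give the diol F5 and Dess–Martin oxidation the α-branched aldehyde F6. Reversible deprotonation with KOt-Bu in the presence of iodomethane would then methylate the smaller aldehyde enolate from the same upper face. This gives 17 directly and bypasses 15 and 16.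

Step 12 (ring-closing aldol condensation). The two hindered partners may condense slowly, and retro-aldol cleavage of the C4–C3 bond of the tertiary β-hydroxy ketone may outrun ring closure. The fallback closes the ring on the protected alcohol under basic conditions and sets out from 17. Silylation (TESOTf, 2,6-lutidine) would give the triethylsilyl ether F7 and Wacker oxidation the keto aldehyde F8. Potassium hydroxide in methanol would close the ring to the silylated enone F9; with no free alkoxide at C4 the retro-aldol path is shut. HF·pyridine would remove the silyl group, and the route is rejoined at 19.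

Further compounds

F1 | step 6 | ethylene ketal of 7, 2'-[dimethyl(phenyl)silyl]-6'-methylidenespiro[1,3-dioxolane-2,8'-bicyclo[3.2.1]octane] | C12(OCCO1)[C@@H]3CC[C@H]([Si](C)(C)c4ccccc4)[C@H]2CC3=C
F2 | step 6 | ketal ketone, 2'-[dimethyl(phenyl)silyl]spiro[1,3-dioxolane-2,8'-bicyclo[3.2.1]octan]-6'-one | C12(OCCO1)[C@@H]3CC[C@H]([Si](C)(C)c4ccccc4)[C@H]2CC3=O
F3 | step 6 | α-bromo ketone, 7'-bromo-2'-[dimethyl(phenyl)silyl]spiro[1,3-dioxolane-2,8'-bicyclo[3.2.1]octan]-6'-one (configuration at C10 not defined) | C12(OCCO1)[C@@H]3CC[C@H]([Si](C)(C)c4ccccc4)[C@H]2C(Br)C3=O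
F4 | step 6 | ketal ester, methyl 2'-[dimethyl(phenyl)silyl]spiro[1,3-dioxolane-2,7'-bicyclo[3.1.1]heptane]-6'-carboxylate (ester syn to the three-carbon bridge) | C12(OCCO1)[C@@H]3CC[C@H]([Si](C)(C)c4ccccc4)[C@H]2[C@H]3C(=O)OC
F5 | step 8 | 6-(hydroxymethyl)-7-(2-methylbut-3-en-2-yl)-2-[dimethyl(phenyl)silyl]bicyclo[3.1.1]heptan-7-ol | C=CC(C)(C)[C@@]1(O)[C@@H]2CC[C@H]([Si](C)(C)c3ccccc3)[C@H]1[C@H]2CO
F6 | step 8 | 7-hydroxy-7-(2-methylbut-3-en-2-yl)-2-[dimethyl(phenyl)silyl]bicyclo[3.1.1]heptane-6-carbaldehyde (C10 epimerisable) | C=CC(C)(C)[C@@]1(O)[C@@H]2CC[C@H]([Si](C)(C)c3ccccc3)[C@H]1[C@H]2C=O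
F7 | step 12 | triethylsilyl ether of 17 | C=CC(C)(C)[C@@]1(O[Si](CC)(CC)CC)[C@@H]2CC[C@H]([Si](C)(C)c3ccccc3)[C@H]1[C@]2(C)C=O
F8 | step 12 | triethylsilyl ether of 18 | CC(=O)C(C)(C)[C@@]1(O[Si](CC)(CC)CC)[C@@H]2CC[C@H]([Si](C)(C)c3ccccc3)[C@H]1[C@]2(C)C=O
F9 | step 12 | triethylsilyl ether of 19 | O=C1C(C)(C)[C@@]2(O[Si](CC)(CC)CC)[C@@H]3CC[C@H]([Si](C)(C)c4ccccc4)[C@H]2[C@]3(C)C=C1
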